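**Retrosynthetic overview**

1. The strategy rests on the pyrrole ring N5–C6–C7–C8–C8a of the pyrrolo[2,1-c][1,4]oxazin-1-one (oxazinone ring C1(=O)–O2–C3–C4–N5–C8a): C6 carries H, the adjacent C7 and C8 carry unlike aryl groups (4-hydroxy-3-iodophenyl and 4-hydroxyphenyl), and C8a carries the carboxyl carbon C1.
2. Late disconnections: three aryl O–CH3 bonds (BBr3), the enol-lactone bond O2–C1 (Ac2O on a keto acid), and N5–C4 (N-alkylation with a phenacyl bromide).
3. Key disconnection: C7–C8 and N5–C8a. The N5–C6–C7 unit comes from a 4-aryl-1-tosyl-1,2,3-triazole (a masked α-imino rhodium carbene), and C8–C8a from the trimethylsilyl enol ether of methyl 4-methoxyphenylpyruvate.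
4. The triazole comes from 3-iodo-4-methoxybenzaldehyde by alkynylation and copper-catalysed cycloaddition with tosyl azide; the enol ether comes from 4-methoxyphenylpyruvic acid by esterification and silylation.
5. Ring order: pyrrole first (step 5), oxazinone second (step 9).

Key step: step 5

Remark on the chemistry: the target has no stereocentre. Ester 6 is drawn as its keto tautomer although arylpyruvates are largely Z-enols. Compounds 1, 3 (as a toluene solution), 5 and 12 are assumed to be commercial.

**Step 1**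
Reactants: 1 3-iodo-4-methoxybenzaldehyde
Product: 2 4-ethynyl-2-iodo-1-methoxybenzene
Conditions: Ohira–Bestmann reagent (1.3 equiv), K2CO3 (2 equiv), MeOH, 0 °C → rt
Reagents that add atoms: dimethyl (1-diazo-2-oxopropyl)phosphonate, CC(=O)C(=[N+]=[N-])P(=O)(OC)OC
Why: Seyferth–Gilbert homologation in the Ohira–Bestmann variant, in which the diazomethylphosphonate anion released by methanolysis adds to the non-enolizable aldehyde and loss of dimethyl phosphate and N2 with a 1,2-shift should give the terminal alkyne without touching the aryl iodide.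

**Step 2**
Reactants: 2 4-ethynyl-2-iodo-1-methoxybenzene; 3 4-methylbenzenesulfonyl azide
Product: 4 4-(3-iodo-4-methoxyphenyl)-1-(4-methylbenzenesulfonyl)-1H-1,2,3-triazole
Conditions: copper thiophene-2-carboxylate Cu(O2CC4H3S) (10 mol %), toluene, 0 °C → rt
Reagents that add atoms: none
Why: Copper-catalysed azide–alkyne cycloaddition, in which the copper acetylide should deliver only the 1,4-disubstituted 1-sulfonyl triazole, while the monovalent copper carboxylate in cold toluene suppresses opening of the copper triazolide to a ketenimine and any coupling at the aryl iodide.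

**Step 3**
Reactants: 5 3-(4-methoxyphenyl)-2-oxopropanoic acid
Product: 6 methyl 3-(4-methoxyphenyl)-2-oxopropanoate
Conditions: DBU (1.0 equiv), MeI (1.2 equiv), DMF, 0 °C → rt
Reagents that add atoms: iodomethane, CI
Why: Carboxylate O-alkylation (SN2) with one equivalent of amidine base, which should esterify the strongly acidic keto acid selectively and avoids the ketal formation that an acid-catalysed esterification in methanol could cause.

**Step 4**
Reactants: 6 methyl 3-(4-methoxyphenyl)-2-oxopropanoate
Product: 7 methyl (2Z)-3-(4-methoxyphenyl)-2-[(trimethylsilyl)oxy]prop-2-enoate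
Conditions: Me3SiCl (1.5 equiv), Et3N (2 equiv), THF, 0 °C → rt; filtered under argon and used directly
Reagents that add atoms: chlorotrimethylsilane, C[Si](C)(C)Cl
Why: Silyl enol ether formation by O-silylation of the already enolized arylpyruvate, which should keep the thermodynamic Z geometry in which the aryl group is trans to the ester.

**Step 5**
Reactants: 4 4-(3-iodo-4-methoxyphenyl)-1-(4-methylbenzenesulfonyl)-1H-1,2,3-triazole; 7 methyl (2Z)-3-(4-methoxyphenyl)-2-[(trimethylsilyl)oxy]prop-2-enoate
Product: 10 methyl 4-(3-iodo-4-methoxyphenyl)-3-(4-methoxyphenyl)-1-(4-methylbenzenesulfonyl)-1H-pyrrole-2-carboxylate, via alpha-diazo imine 8 (not isolated), via silyloxy dihydropyrrole 9 (not isolated)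
Conditions: 7 (2.5 equiv), Rh2(O2CC7H15)4 (2 mol %), dry 1,2-dichloroethane, 80 °C; then TsOH·H2O (20 mol %), 80 °C
Reagents that add atoms: none
Why: Triazole 4 is in ring–chain equilibrium with α-diazo imine 8, which loses N2 on the dirhodium tetracarboxylate to give a rhodium-bound α-imino carbene whose carbene carbon (future C7) carries the iodoaryl group; the β-carbon of enol ether 7 (future C8) attacks that carbon, the sulfonylated nitrogen (N5) of the resulting azaallyl/oxocarbenium zwitterion closes on the silyloxy-bearing carbon (future C8a) to give dihydropyrrole 9, and acid then removes trimethylsilanol across C8–C8a. The closest known reaction is the dirhodium-catalysed denitrogenative transannulation of 1-sulfonyl-1,2,3-triazoles with silyl and alkyl enol ethers to pyrroles, applied here to an enol ether that carries an ester on its oxygenated carbon and is therefore less nucleophilic and more hindered than the usual partners, which is why 7 is used in excess. The pyrrole ring is closed by a stepwise polar formal [3+2] annulation, the C–N bond arising from 5-exo-trig attack of nitrogen on the oxocarbenium carbon. No stereocentre remains, since the two sp3 centres of 9 form without control and both are erased on aromatization. The step needs a single orientation of the two partners, and polarity secures it: the only nucleophilic carbon of 7 is the aryl-bearing β-carbon and the only electrophilic carbon of the carbene is the one bearing the iodoaryl group, so the ester carbon must end next to nitrogen, and a cyclopropane, if it formed, would open to the same zwitterion. Chemoselectivity should hold because the enol ether is far more nucleophilic than the anisole rings and because a divalent rhodium carboxylate does not insert into the carbon–iodine bond.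

**Step 6**
Reactants: 10 methyl 4-(3-iodo-4-methoxyphenyl)-3-(4-methoxyphenyl)-1-(4-methylbenzenesulfonyl)-1H-pyrrole-2-carboxylate
Product: 11 methyl 4-(3-iodo-4-methoxyphenyl)-3-(4-methoxyphenyl)-1H-pyrrole-2-carboxylate
Conditions: K2CO3 (2 equiv), MeOH/THF, rt
Reagents that add atoms: none
Why: Nucleophilic N–S cleavage (sulfonyl transfer to methoxide), which should be fast because the ester-stabilized pyrrolide is a good leaving group, while transesterification of the methyl ester is degenerate and the aryl iodide is inert.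

**Step 7**
Reactants: 11 methyl 4-(3-iodo-4-methoxyphenyl)-3-(4-methoxyphenyl)-1H-pyrrole-2-carboxylate; 12 2-bromo-1-(4-methoxyphenyl)ethanone
Product: 13 methyl 4-(3-iodo-4-methoxyphenyl)-3-(4-methoxyphenyl)-1-[2-(4-methoxyphenyl)-2-oxoethyl]-1H-pyrrole-2-carboxylate
Conditions: 12 (1.2 equiv), K2CO3 (2 equiv), acetone, reflux
Reagents that add atoms: none
Why: N-alkylation (SN2) of the pyrrolide, whose N–H is acidified by the 2-ester, with a reactive α-bromo ketone, which should install C4 and C3 with the third aryl group.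

**Step 8**
Reactants: 13 methyl 4-(3-iodo-4-methoxyphenyl)-3-(4-methoxyphenyl)-1-[2-(4-methoxyphenyl)-2-oxoethyl]-1H-pyrrole-2-carboxylate
Product: 14 4-(3-iodo-4-methoxyphenyl)-3-(4-methoxyphenyl)-1-[2-(4-methoxyphenyl)-2-oxoethyl]-1H-pyrrole-2-carboxylic acid
Conditions: KOH (5 equiv), MeOH/THF/H2O, 60 °C; then 1 M HCl
Reagents that add atoms: potassium hydroxide, [K+].[OH-]
Why: Saponification (acyl-oxygen ester hydrolysis), which should be clean because the ketone α-carbon could reach the ester only through a four-membered ring, and acidification releases the acid.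

**Step 9**
Reactants: 14 4-(3-iodo-4-methoxyphenyl)-3-(4-methoxyphenyl)-1-[2-(4-methoxyphenyl)-2-oxoethyl]-1H-pyrrole-2-carboxylic acid
Product: 16 7-(3-iodo-4-methoxyphenyl)-3,8-bis(4-methoxyphenyl)-1H-pyrrolo[2,1-c][1,4]oxazin-1-one, via mixed acetic anhydride 15 (not isolated)
Conditions: Ac2O, NaOAc (0.5 equiv), 120 °C
Reagents that add atoms: none
Why: Enol lactonization, in which the acid is activated as mixed anhydride 15 and the enol oxygen of the phenacyl ketone attacks the activated carbonyl (6-exo-trig acyl substitution) to form O2–C1, the ketone having only one α-carbon so that a single enol ester can form.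

**Step 10**
Reactants: 16 7-(3-iodo-4-methoxyphenyl)-3,8-bis(4-methoxyphenyl)-1H-pyrrolo[2,1-c][1,4]oxazin-1-one
Product: 18 lukianol B, via tris(dibromoboryl) ether 17 (not isolated)
Conditions: BBr3 (9 equiv), CH2Cl2, −78 °C → rt; then H2O, 0 °C
Reagents that add atoms: none
Why: Lewis-acid aryl methyl ether cleavage, in which each ether oxygen binds boron and bromide attacks the methyl group (SN2), the aryl borates being hydrolysed on work-up, while the pyrrole-conjugated enol lactone and the carbon–iodine bond should persist at or below room temperature.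

**Compound list**

1 | 3-iodo-4-methoxybenzaldehyde | COc1ccc(C=O)cc1I | starting material
2 | 4-ethynyl-2-iodo-1-methoxybenzene | COc1ccc(C#C)cc1I | intermediate
3 | 4-methylbenzenesulfonyl azide | Cc1ccc(cc1)S(=O)(=O)N=[N+]=[N-] | starting material
4 | 4-(3-iodo-4-methoxyphenyl)-1-(4-methylbenzenesulfonyl)-1H-1,2,3-triazole | Cc1ccc(cc1)S(=O)(=O)n1cc(nn1)-c1ccc(OC)c(I)c1 | intermediate
5 | 3-(4-methoxyphenyl)-2-oxopropanoic acid | COc1ccc(CC(=O)C(=O)O)cc1 | starting material
6 | methyl 3-(4-methoxyphenyl)-2-oxopropanoate (keto form drawn; largely the Z-enol) | COC(=O)C(=O)Cc1ccc(OC)cc1 | intermediate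
7 | methyl (2Z)-3-(4-methoxyphenyl)-2-[(trimethylsilyl)oxy]prop-2-enoate | COC(=O)/C(O[Si](C)(C)C)=C/c1ccc(OC)cc1 | intermediate
8 | N-[(1E)-2-diazo-2-(3-iodo-4-methoxyphenyl)ethylidene]-4-methylbenzenesulfonamide (formed in the flask) | Cc1ccc(cc1)S(=O)(=O)/N=C/C(=[N+]=[N-])c1ccc(OC)c(I)c1 | intermediate
9 | methyl 4-(3-iodo-4-methoxyphenyl)-3-(4-methoxyphenyl)-1-(4-methylbenzenesulfonyl)-2-[(trimethylsilyl)oxy]-2,3-dihydro-1H-pyrrole-2-carboxylate (formed in the flask; racemic, C2/C3 diastereomer mixture) | COC(=O)C1(O[Si](C)(C)C)C(c2ccc(OC)cc2)C(c2ccc(OC)c(I)c2)=CN1S(=O)(=O)c1ccc(C)cc1 | intermediate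
10 | methyl 4-(3-iodo-4-methoxyphenyl)-3-(4-methoxyphenyl)-1-(4-methylbenzenesulfonyl)-1H-pyrrole-2-carboxylate | COC(=O)c1c(-c2ccc(OC)cc2)c(-c2ccc(OC)c(I)c2)cn1S(=O)(=O)c1ccc(C)cc1 | intermediate
11 | methyl 4-(3-iodo-4-methoxyphenyl)-3-(4-methoxyphenyl)-1H-pyrrole-2-carboxylate | COC(=O)c1[nH]cc(-c2ccc(OC)c(I)c2)c1-c1ccc(OC)cc1 | intermediate
12 | 2-bromo-1-(4-methoxyphenyl)ethanone | COc1ccc(cc1)C(=O)CBr | starting material
13 | methyl 4-(3-iodo-4-methoxyphenyl)-3-(4-methoxyphenyl)-1-[2-(4-methoxyphenyl)-2-oxoethyl]-1H-pyrrole-2-carboxylate | COC(=O)c1c(-c2ccc(OC)cc2)c(-c2ccc(OC)c(I)c2)cn1CC(=O)c1ccc(OC)cc1 | intermediate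
14 | 4-(3-iodo-4-methoxyphenyl)-3-(4-methoxyphenyl)-1-[2-(4-methoxyphenyl)-2-oxoethyl]-1H-pyrrole-2-carboxylic acid | OC(=O)c1c(-c2ccc(OC)cc2)c(-c2ccc(OC)c(I)c2)cn1CC(=O)c1ccc(OC)cc1 | intermediate
15 | acetic 4-(3-iodo-4-methoxyphenyl)-3-(4-methoxyphenyl)-1-[2-(4-methoxyphenyl)-2-oxoethyl]-1H-pyrrole-2-carboxylic anhydride (formed in the flask) | CC(=O)OC(=O)c1c(-c2ccc(OC)cc2)c(-c2ccc(OC)c(I)c2)cn1CC(=O)c1ccc(OC)cc1 | intermediate
16 | 7-(3-iodo-4-methoxyphenyl)-3,8-bis(4-methoxyphenyl)-1H-pyrrolo[2,1-c][1,4]oxazin-1-one (tri-O-methyllukianol B) | O=c1oc(-c2ccc(OC)cc2)cn2cc(-c3ccc(OC)c(I)c3)c(-c3ccc(OC)cc3)c12 | intermediate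
17 | 7-{4-[(dibromoboranyl)oxy]-3-iodophenyl}-3,8-bis{4-[(dibromoboranyl)oxy]phenyl}-1H-pyrrolo[2,1-c][1,4]oxazin-1-one (formed in the flask) | O=c1oc(-c2ccc(OB(Br)Br)cc2)cn2cc(-c3ccc(OB(Br)Br)c(I)c3)c(-c3ccc(OB(Br)Br)cc3)c12 | intermediate
18 | lukianol B, 7-(4-hydroxy-3-iodophenyl)-3,8-bis(4-hydroxyphenyl)-1H-pyrrolo[2,1-c][1,4]oxazin-1-one | O=c1oc(-c2ccc(O)cc2)cn2cc(-c3ccc(O)c(I)c3)c(-c3ccc(O)cc3)c12 | target

**Step count**

Total steps: 10. Longest linear sequence: 8 steps (1 → 2 → 4 → 10 → 11 → 13 → 14 → 16 → 18; the branch 5 → 6 → 7 → 10 → … → 18 is equally long).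

**Steps most likely to fail**

Step 5. Carbon–carbon bond formation between the rhodium carbene and the ester-deactivated, trisubstituted enol ether may be too slow. The carbene would then be consumed by traces of water, by its own diazo precursor or by the anisole rings, and the silyloxy dihydropyrrole may also resist loss of silanol. The fallback builds the same C7–C8 and N5–C8a bonds by polar chemistry without a carbene; it sets out from 1 and 6 and returns at 11, so that steps 1, 2, 4, 5 and 6 are not needed.
- Henry condensation of 1 with nitromethane (NH4OAc, AcOH, 90 °C) should give (E)-2-iodo-1-methoxy-4-(2-nitroethenyl)benzene F1.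
- Base-catalysed Michael addition of keto ester 6 through its benzylic carbon (Et3N cat., CH2Cl2, rt) should give methyl 4-(3-iodo-4-methoxyphenyl)-3-(4-methoxyphenyl)-5-nitro-2-oxopentanoate F2 as a diastereomer mixture.
- Reduction of the nitro group with Fe powder in AcOH/EtOH at 70 °C should give methyl 5-amino-4-(3-iodo-4-methoxyphenyl)-3-(4-methoxyphenyl)-2-oxopentanoate F3, which is not isolated and should condense onto the keto group to give methyl 3-(3-iodo-4-methoxyphenyl)-4-(4-methoxyphenyl)-3,4-dihydro-2H-pyrrole-5-carboxylate F4.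
- Dehydrogenation with DDQ (toluene, rt → 60 °C) should give 11, which continues with step 7.

Step 4. The trimethylsilyl enol ether may hydrolyse back to 6 during isolation, or through traces of water and acid in the hot rhodium step, so that too little nucleophile reaches the carbene. The fallback replaces it with a bench-stable alkyl enol ether; it sets out from 6 and returns at 10.
- O-methylation of the enol of 6 (Me2SO4, Cs2CO3, DMF, 0 °C) should give methyl (2Z)-2-methoxy-3-(4-methoxyphenyl)prop-2-enoate F5, which can be chromatographed and stored.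
- Transannulation of 4 with F5 (Rh2(O2CC7H15)4, 1,2-dichloroethane, 80 °C) should pass through 8 and methyl 4-(3-iodo-4-methoxyphenyl)-2-methoxy-3-(4-methoxyphenyl)-1-(4-methylbenzenesulfonyl)-2,3-dihydro-1H-pyrrole-2-carboxylate F6 (not isolated).
- Loss of methanol with TsOH·H2O at 80 °C should give 10.

Step 10. Cleavage of the third methyl ether may lag behind Lewis-acid opening of the enol lactone or its hydrolysis on work-up, and long exposure of the ortho-iodophenol to HBr invites protodeiodination. The fallback cleaves the ethers before the lactone exists, closes the lactone under acetylation and ends with a mild ester cleavage; it sets out from 13 and returns at 18.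
- BBr3 (CH2Cl2, −78 → 0 °C, quenched as soon as the ethers are consumed) on ester 13 should give methyl 4-(4-hydroxy-3-iodophenyl)-3-(4-hydroxyphenyl)-1-[2-(4-hydroxyphenyl)-2-oxoethyl]-1H-pyrrole-2-carboxylate F7.
- Saponification (KOH, MeOH/H2O, 60 °C, then HCl) should give 4-(4-hydroxy-3-iodophenyl)-3-(4-hydroxyphenyl)-1-[2-(4-hydroxyphenyl)-2-oxoethyl]-1H-pyrrole-2-carboxylic acid F8.
- Ac2O/NaOAc at 120 °C should close the lactone and acetylate the three phenols to give 7-[4-(acetyloxy)-3-iodophenyl]-3,8-bis[4-(acetyloxy)phenyl]-1H-pyrrolo[2,1-c][1,4]oxazin-1-one F9.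
- Methanolysis of the aryl acetates (NH4OAc, MeOH/H2O, rt) should return 18, the lactone carbonyl being deactivated by conjugation with the pyrrole nitrogen.

**Further compounds**

F1 | step 5 | (E)-2-iodo-1-methoxy-4-(2-nitroethenyl)benzene | COc1ccc(/C=C/[N+](=O)[O-])cc1I
F2 | step 5 | methyl 4-(3-iodo-4-methoxyphenyl)-3-(4-methoxyphenyl)-5-nitro-2-oxopentanoate (diastereomer mixture) | COC(=O)C(=O)C(c1ccc(OC)cc1)C(C[N+](=O)[O-])c1ccc(OC)c(I)c1
F3 | step 5 | methyl 5-amino-4-(3-iodo-4-methoxyphenyl)-3-(4-methoxyphenyl)-2-oxopentanoate (not isolated) | COC(=O)C(=O)C(c1ccc(OC)cc1)C(CN)c1ccc(OC)c(I)c1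
F4 | step 5 | methyl 3-(3-iodo-4-methoxyphenyl)-4-(4-methoxyphenyl)-3,4-dihydro-2H-pyrrole-5-carboxylate (diastereomer mixture) | COC(=O)C1=NCC(c2ccc(OC)c(I)c2)C1c1ccc(OC)cc1
F5 | step 4 | methyl (2Z)-2-methoxy-3-(4-methoxyphenyl)prop-2-enoate | COC(=O)/C(OC)=C/c1ccc(OC)cc1
F6 | step 4 | methyl 4-(3-iodo-4-methoxyphenyl)-2-methoxy-3-(4-methoxyphenyl)-1-(4-methylbenzenesulfonyl)-2,3-dihydro-1H-pyrrole-2-carboxylate (not isolated; diastereomer mixture) | COC(=O)C1(OC)C(c2ccc(OC)cc2)C(c2ccc(OC)c(I)c2)=CN1S(=O)(=O)c1ccc(C)cc1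
F7 | step 10 | methyl 4-(4-hydroxy-3-iodophenyl)-3-(4-hydroxyphenyl)-1-[2-(4-hydroxyphenyl)-2-oxoethyl]-1H-pyrrole-2-carboxylate | COC(=O)c1c(-c2ccc(O)cc2)c(-c2ccc(O)c(I)c2)cn1CC(=O)c1ccc(O)cc1
F8 | step 10 | 4-(4-hydroxy-3-iodophenyl)-3-(4-hydroxyphenyl)-1-[2-(4-hydroxyphenyl)-2-oxoethyl]-1H-pyrrole-2-carboxylic acid | OC(=O)c1c(-c2ccc(O)cc2)c(-c2ccc(O)c(I)c2)cn1CC(=O)c1ccc(O)cc1
F9 | step 10 | 7-[4-(acetyloxy)-3-iodophenyl]-3,8-bis[4-(acetyloxy)phenyl]-1H-pyrrolo[2,1-c][1,4]oxazin-1-one | CC(=O)Oc1ccc(cc1)-c1cn2cc(-c3ccc(OC(C)=O)c(I)c3)c(-c3ccc(OC(C)=O)cc3)c2c(=O)o1
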